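6 questions stand: which flask ends highest in X, and how much X each of the 5 flasks holds at 2.0 min.

| flask | J | D | L | remark | time |
|---|---|---|---|---|---|
| elm | 0.050 M | 0.050 M | 0.50 mM | run made earlier |  |
| birch | 0.050 M | 0.025 M | 0.50 mM | run made earlier |  |
| alder | 0.050 M | 0.10 M | 0.50 mM | run made earlier |  |
| winter | 0.050 M (in portions, 5, over 1.5 min) | 0.0500 M | 0.50 mM | first portion at the start, last at 1.5 min | 2.0 min |
| dawn | 0.050 M | 0.0500 M (fed, over 1.5 min) | 0.50 mM | all else is in the flask from the start; the feed brings no volume worth counting | 2.0 min |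
| noon | 0.050 M | 0.0500 M | 0.50 mM | everything together at the start | 2.0 min |
| dusk | 0.050 M (fed, over 10 s) | 0.0500 M | 0.50 mM | all else is in the flask from the start; the feed brings no volume worth counting | 2.0 min |
| autumn | 0.050 M (fed, over 1.5 min) | 0.0500 M | 0.50 mM | all else is in the flask from the start; the feed brings no volume worth counting | 2.0 min |

| run | time / s | X / % | E / % |
|---|---|---|---|
| elm | 10.0 | 1 | 8 |
| elm | 12.0 | 0 | 11 |
| elm | 30.0 | 1 | 23 |
| elm | 80.0 | 10 | 54 |
| birch | 30.0 | 1 | 31 |
| birch | 60.0 | 3 | 52 |
| birch | 90.0 | 13 | 61 |
| birch | 120 | 21 | 64 |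
| alder | 30.0 | 0 | 20 |
| alder | 60.0 | 3 | 38 |
| alder | 90.0 | 6 | 53 |
| alder | 120 | 12 | 59 |

(standard deviation of a reading: 1.5 percentage points)

- steps thought possible: J + L <-> G; G -> L + E; D + L <-> Q; Q -> L + Z; E + L <-> X + L

1. the flask that comes out highest in amount of X, in percent of the J charged, or "all alike" when all lie within 1.5 percentage points (winter / dawn / noon / dusk / autumn / all alike)
2. X at the end, in percent of the J charged, winter
3. X at the end, in percent of the J charged, dawn
4. X at the end, in percent of the J charged, noon
5. X at the end, in percent of the J charged, dusk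
6. X at the end, in percent of the J charged, autumn

E turns to X on free L, while G and Q hold part of L. The reckoning takes that binding as balanced and lets one constant carry the L left free. For a run, this is its X at the last reading divided by the area under its E readings. Birch gives 0.00398 s⁻¹ and alder 0.00285 s⁻¹. Their mean, 0.00341 s⁻¹, is the X clock w, a pseudo-first-order constant: X gained per E present per second.

Noon repeats the elm recipe, but elm stops at 80.0 s, so noon's X can be reached in two ways. The first brackets noon in D: birch and alder, at 120 s, average 16.5 %. The second continues elm by itself. Elm's own clock is 0.00437 s⁻¹. With E ending near the birch and alder mean, 61.5 %, this gives 20.1 %. The two part by 3.6 percentage points. The second way leans on one elm reading, X of 10 %. Birch and alder, interpolated to that time, average 7.33 %, so that reading stands 2.7 points higher, against a scatter of 1.5 points. The bracket is kept.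

A steady feed over a time T, or equal portions over it, brings J on average T/2 late. X then loses about w·(T/2) times the final E. Dusk comes to 15.5 %, and winter and autumn to 7.06 %, both less than noon. Dawn starts with less D, as birch does, and birch's 21 % is more than the bracket. So this reckoning puts dawn highest, between the bracket and birch's reading.

The forecast named dawn, with 9 % for winter, 20 % for dawn, 17 % for noon, 16.5 % for dusk and 8.5 % for autumn, and it placed dawn first on the ground that “Feeding D keeps more L available, so E comes sooner”. The flasks give 10.3 % in winter, 19.1 % in dawn, 17.3 % in noon, 16.4 % in dusk and 9.99 % in autumn, so dawn is highest.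

    J + L ⇌ G (K = 38.0 M⁻¹, k = 100 M⁻¹ s⁻¹)
    G → L + E (k = 2.90 s⁻¹)
    D + L ⇌ Q (K = 59.0 M⁻¹, k = 62.0 M⁻¹ s⁻¹)
    Q → L + Z (k = 2.80 s⁻¹)
    E + L ⇌ X + L, rate k5*[L]*[E] forward; the back reaction follows from the equilibrium constant (K = 23.0, k = 12.0 M⁻¹ s⁻¹)

Noon stands 7.3 points above autumn, while the clock reckoned 9.44 %. The neighbour of autumn is charged with 0.0013 M of L, and its clock, scaled with c_L, runs at 0.00887 s⁻¹. Its J is nearly all turned over, with 3.12 % left, and the fed J has stood in this neighbour for 75.0 s on average. That reckons X at 47.1 %. The neighbour holds 48.8 % of X beside 48.0 % of E.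

All runs were computed on assumed constants; the scatter is artificial.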